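The ten-membered ring of the target hides a 1,5-diene flanked by carbonyl carbons: C1=C10, conjugated to ester C14, and C4=C5 (the later epoxide) beside lactone carbinol C6. Both alkenes are traced back to one cyclobutane, so that C1–C2–C3–C4 with methyl C15 comes from 1-methylcyclobutene and C5–C10 with C14 from a six-membered enone having C6 as its ketone. Irradiation joins C1 to C10 and C4 to C5 in a single operation; heating afterwards breaks C1–C4 and C5–C10 and releases the cyclodecadiene. The precursor is an enantiopure 3-(methoxycarbonyl)cyclohex-2-enone carrying the C7 acetate arm and separately silylated C8 and C9 oxygens, all cis.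

Key step: step 9

Remark on the chemistry: germacrane numbering is used for every compound (ring C1–C10, lactone arm C11–C13, ester carbon C14, methyl C15), β is the face of the C7 arm in the target, "ring-cis/ring-trans" refers to the two ring bonds at an alkene, and 1-methylcyclobutene is assumed not to be a stock item (made in step 8).

Step 1
Reactants: 1 (1S,2S)-3-bromocyclohexa-3,5-diene-1,2-diol
Product: 2 (1S,2S)-3-bromocyclohex-3-ene-1,2-diol
Conditions: KO2CN=NCO2K, AcOH, MeOH, 0 °C to rt
Reagents that add atoms: none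
Why: Diimide reduction: the HN=NH released in the flask should saturate only the unhindered disubstituted C6=C7 alkene and leave the bromine-bearing C5=C10 alkene and both carbinol centres untouched.

Step 2
Reactants: 2 (1S,2S)-3-bromocyclohex-3-ene-1,2-diol
Product: 3 (1S,6S)-2-bromo-6-(triethylsilyloxy)cyclohex-2-en-1-ol
Conditions: Et3SiCl (1.05 equiv), imidazole, CH2Cl2, −78 to −40 °C
Reagents that add atoms: chlorotriethylsilane, CC[Si](Cl)(CC)CC
Why: Silyl ether formation under steric control: the homoallylic C8 hydroxyl, remote from the vinylic bromine, is the less hindered one and should react first at low temperature, which marks C8 with the more labile silyl group for its late, separate release.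

Step 3
Reactants: 3 (1S,6S)-2-bromo-6-(triethylsilyloxy)cyclohex-2-en-1-ol
Product: 4 (1S,6S)-2-bromo-1-(tert-butyldimethylsilyloxy)-6-(triethylsilyloxy)cyclohex-2-ene
Conditions: TBSOTf, 2,6-lutidine, CH2Cl2, −78 to 0 °C
Reagents that add atoms: tert-butyldimethylsilyl trifluoromethanesulfonate, CC(C)(C)[Si](C)(C)OS(=O)(=O)C(F)(F)F
Why: Silylation of the remaining allylic C9 hydroxyl with the reactive silyl triflate gives the acid-stable TBS ether that stays on until the last but one step; no stereocentre changes.

Step 4
Reactants: 4 (1S,6S)-2-bromo-1-(tert-butyldimethylsilyloxy)-6-(triethylsilyloxy)cyclohex-2-ene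
Product: 5 methyl (5S,6R)-6-(tert-butyldimethylsilyloxy)-5-(triethylsilyloxy)cyclohex-1-ene-1-carboxylate
Conditions: Pd(PPh3)4 (5 mol%), CO (1 atm), MeOH, Et3N, DMF, 70 °C
Reagents that add atoms: carbon monoxide, [C-]#[O+]; methanol, CO
Why: Palladium-catalysed methoxycarbonylation: oxidative addition of zerovalent palladium to the vinyl C10–Br bond, CO insertion and methanolysis of the acyl complex install ester carbon C14 without moving the alkene.

Step 5
Reactants: 5 methyl (5S,6R)-6-(tert-butyldimethylsilyloxy)-5-(triethylsilyloxy)cyclohex-1-ene-1-carboxylate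
Product: 6 methyl (5S,6R)-6-(tert-butyldimethylsilyloxy)-3-oxo-5-(triethylsilyloxy)cyclohex-1-ene-1-carboxylate
Conditions: Mn(OAc)3·2H2O (10 mol%), tBuOOH (5 equiv), 3 Å MS, EtOAc, rt
Reagents that add atoms: tert-butyl hydroperoxide, CC(C)(C)OO
Why: Metal-catalysed allylic C–H oxidation with tert-butyl hydroperoxide (Kharasch-type peroxidation, then collapse to the ketone): of the two allylic sites only the C6 methylene can give an enone, the C9 methine being tertiary and shielded by its TBS ether, so the C5=C10–C6=O chromophore forms without touching C8 or C9.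

Step 6
Reactants: 6 methyl (5S,6R)-6-(tert-butyldimethylsilyloxy)-3-oxo-5-(triethylsilyloxy)cyclohex-1-ene-1-carboxylate; 7 methyl bromoacetate
Product: 9 methyl (4S,5S,6R)-6-(tert-butyldimethylsilyloxy)-4-(2-methoxy-2-oxoethyl)-3-oxo-5-(triethylsilyloxy)cyclohex-1-ene-1-carboxylate, via lithium enolate 8 (not isolated)
Conditions: LiN(SiMe3)2 (1.1 equiv), THF, −78 °C; then 7, −78 to −40 °C
Reagents that add atoms: none
Why: Kinetic enolate alkylation at the α′ carbon: LiN(SiMe3)2 removes a C7 proton and methyl bromoacetate enters anti to the neighbouring C8 silyloxy group, which puts the arm on the α face, i.e. the C7 epimer of what is needed; this is accepted and corrected in step 7.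

Step 7
Reactants: 9 methyl (4S,5S,6R)-6-(tert-butyldimethylsilyloxy)-4-(2-methoxy-2-oxoethyl)-3-oxo-5-(triethylsilyloxy)cyclohex-1-ene-1-carboxylate
Product: 11 methyl (4R,5S,6R)-6-(tert-butyldimethylsilyloxy)-4-(2-methoxy-2-oxoethyl)-3-oxo-5-(triethylsilyloxy)cyclohex-1-ene-1-carboxylate, via lithium enolate 10 (not isolated)
Conditions: LiN(SiMe3)2 (1.1 equiv), THF, −78 °C; then AcOH in THF, −78 °C
Reagents that add atoms: none
Why: Epimerisation by deprotonation and kinetic protonation: the amide is strong enough for the ketone α-CH but not for the ester arm, and the tetrasubstituted enolate should be protonated at C7 on the open α face opposite the two β-silyloxy groups, placing the arm β (cis to C8–O) as in the target; the product is the less stable epimer and meets no base until C6 is reduced.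

Step 8
Reactants: 12 methylenecyclobutane
Product: 13 1-methylcyclobutene
Conditions: Na on Al2O3 (cat.), neat, 0 to 25 °C; fractional distillation
Reagents that add atoms: none
Why: Base-catalysed alkene isomerisation through the allylic anion; the endocyclic trisubstituted alkene should predominate at equilibrium and residual 12 is removed by distillation.

Step 9
Reactants: 11 methyl (4R,5S,6R)-6-(tert-butyldimethylsilyloxy)-4-(2-methoxy-2-oxoethyl)-3-oxo-5-(triethylsilyloxy)cyclohex-1-ene-1-carboxylate; 13 1-methylcyclobutene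
Product: 14 cis-anti-cis tricyclic photoadduct (cyclobutane C1–C10–C5–C4 on the α face of the six-membered ring)
Conditions: hν (350 nm, Pyrex), 13 (8 equiv), degassed CH2Cl2, −40 °C; then filtration through neutral Al2O3
Reagents that add atoms: none
Why: Excitation of the C5=C10–C6=O enone gives a triplet that adds to 13 stepwise through a 1,4-biradical, as in the established photocycloaddition of cyclic enones to cyclobutenes. Either first bond that leads to the required orientation (C10–C1 or C5–C4) leaves a tertiary radical, whereas the reverse orientation would have to join the fully substituted C10 to the methyl-bearing C4, so the ester on C10 should direct C1 to C10 and C4 to C5. The single ring closed is the cyclobutane C1–C10–C5–C4, formed by intermolecular union and collapse of the biradical, and it holds the complete C1–C10 perimeter still stapled by C1–C4 and C5–C10. C10 and C5 are set by approach of 13 to the α face, opposite the β-oriented C9–OTBS, C8–OTES and C7 arm, while C1 and C4 are cis by the ring of 13 and the two outer rings end anti through the less crowded closure. The six–four fusion should be cis, and any trans-fused ketone is expected to relax at C5 on neutral Al2O3 faster than the C7 centre can epimerise. The selectivities needed are orientation (secured by substitution at C10) and cis-anti-cis topology (secured by the β substituents and ring strain), since C1, C4, C5 and C10 are later erased and only that topology steers the alkene geometry of step 10.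

Step 10
Reactants: 14 cis-anti-cis tricyclic photoadduct
Product: 15 cyclodeca-1(10),4-dien-6-one (ring-cis C1=C10 enoate, ring-trans C4=C5 enone; 7β arm, 8β-OTES, 9β-OTBS)
Conditions: degassed toluene, BHT (trace), sealed tube, 180 °C
Reagents that add atoms: none
Why: Thermal cycloreversion of the bicyclo[2.2.0]hexane core (formal retro-[2+2]): homolysis of the central C1–C4 bond gives a cyclohexane-1,4-diyl that fragments along the doubly activated C5–C10 bond, and the chair diyl with C6 equatorial and C9 axial should deliver the ring-trans C4=C5 enone together with the ring-cis C1=C10 enoate, whose conjugation to C6=O and C14 disfavours onward Cope rearrangement.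

Step 11
Reactants: 15 cyclodeca-1(10),4-dien-6-one
Product: 17 trans-fused 12,6α-lactone (8β-OTES, 9β-OTBS), via 6α-hydroxy ester 16 (not isolated)
Conditions: NaBH4, CeCl3·7H2O, MeOH, −78 °C; then PPTS (cat.), PhH, 50 °C
Reagents that add atoms: none
Why: Luche 1,2-reduction followed by acid-catalysed lactonisation: hydride should reach C6 from the ring periphery on the β face in the conformer whose carbonyl oxygen points α, away from the β groups at C7–C9, setting the 6α-alcohol (trans to the C7 arm), which then closes the γ-lactone onto the methyl ester with loss of methanol.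

Step 12
Reactants: 17 trans-fused 12,6α-lactone
Product: 19 11-(dimethylaminomethyl) lactone, via lactone lithium enolate 18 (not isolated)
Conditions: LiN(iPr)2, THF, −78 °C; then CH2=NMe2+ I−, −78 to 0 °C
Reagents that add atoms: dimethylmethyleneiminium iodide, C=[N+](C)C.[I-]
Why: Mannich-type aminomethylation of the lactone enolate with the preformed iminium salt introduces C13 at C11; the configuration of the new C11 centre is irrelevant because it becomes sp2 in step 13.

Step 13
Reactants: 19 11-(dimethylaminomethyl) lactone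
Product: 21 α-methylene lactone (8β-OTES, 9β-OTBS), via methiodide 20 (not isolated)
Conditions: MeI, THF, rt; then NaHCO3 (aq), CH2Cl2, rt
Reagents that add atoms: none
Why: N-Methylation and base-induced β-elimination of trimethylamine (Hofmann-type) unveil the C11=C13 exocyclic alkene; no stereocentre is formed.

Step 14
Reactants: 21 α-methylene lactone (8β-OTES, 9β-OTBS)
Product: 22 8β-hydroxy α-methylene lactone (9β-OTBS)
Conditions: PPTS, MeOH, 0 °C to rt
Reagents that add atoms: none
Why: Acid-catalysed methanolysis of a silyl ether: the secondary triethylsilyl ether at C8 is cleaved far faster than the TBS ether at C9, so only the C8 hydroxyl is freed.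

Step 15
Reactants: 23 tiglic acid
Product: 24 (E)-2-methylbut-2-en-1-ol
Conditions: LiAlH4, Et2O, 0 °C
Reagents that add atoms: none
Why: Hydride reduction of the carboxylic acid to the primary allylic alcohol; the conjugated E alkene is not reduced under these conditions.

Step 16
Reactants: 24 (E)-2-methylbut-2-en-1-ol
Product: 25 [(2R,3R)-2,3-dimethyloxiran-2-yl]methanol
Conditions: Ti(OiPr)4 (10 mol%), D-(−)-diethyl tartrate (12 mol%), tBuOOH, 4 Å MS, CH2Cl2, −20 °C
Reagents that add atoms: tert-butyl hydroperoxide, CC(C)(C)OO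
Why: Sharpless asymmetric epoxidation: with the D-(−)-tartrate ligand the titanium peroxide delivers oxygen to the alkene face that gives the (2R,3R)-epoxy alcohol, so both oxirane centres are set by the catalyst and the cis relationship of the two methyls comes from the E alkene.

Step 17
Reactants: 25 [(2R,3R)-2,3-dimethyloxiran-2-yl]methanol
Product: 26 (2S,3R)-2,3-dimethyloxirane-2-carboxylic acid
Conditions: TEMPO (cat.), NaOCl (cat.), NaClO2, MeCN–phosphate buffer (pH 6.7), 35 °C
Reagents that add atoms: sodium chlorite, [Na+].[O-]Cl=O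
Why: TEMPO-catalysed chlorite oxidation of the primary alcohol to the acid under buffered conditions that spare the oxirane; the centres are unchanged (C2 becomes S only through a change in substituent priority).

Step 18
Reactants: 22 8β-hydroxy α-methylene lactone (9β-OTBS); 26 (2S,3R)-2,3-dimethyloxirane-2-carboxylic acid
Product: 28 8β-[(2S,3R)-2,3-dimethyloxirane-2-carbonyloxy] lactone (9β-OTBS), via mixed anhydride 27 (not isolated)
Conditions: 26, 2,4,6-Cl3C6H2COCl, Et3N, toluene, rt; then 22, DMAP, toluene, rt
Reagents that add atoms: none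
Why: Yamaguchi esterification: the mixed anhydride acylates the only free hydroxyl (C8) under DMAP catalysis with retention at C8, the hindered α-quaternary acid carrying its two centres unchanged.

Step 19
Reactants: 28 8β-acyloxy lactone (9β-OTBS)
Product: 29 9β-hydroxy 8β-acyloxy lactone with the C4=C5 alkene (4,5-deoxy target)
Conditions: HF·pyridine, pyridine, THF, 0 °C to rt
Reagents that add atoms: none
Why: Fluoride-mediated cleavage of the C9 TBS ether under buffered acidic conditions, chosen instead of basic fluoride so that the C8 ester cannot migrate to C9 and the electron-poor side-chain oxirane stays intact.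

Step 20
Reactants: 29 9β-hydroxy 8β-acyloxy lactone with the C4=C5 alkene
Product: 30 target CNP0262846.1
Conditions: mCPBA, NaHCO3, CH2Cl2, 0 °C
Reagents that add atoms: 3-chloroperoxybenzoic acid, OOC(=O)c1cccc(Cl)c1
Why: Prilezhaev epoxidation: the peracid reacts only with the electron-rich trisubstituted C4=C5 alkene (the enoate and the α-methylene lactone are electron-poor) and should attack its exposed outer face in the preferred ring conformer, giving the 4α,5β-oxide (4R,5R) with retention of the ring-trans geometry.

Compound list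

1 | (1S,2S)-3-bromocyclohexa-3,5-diene-1,2-diol | BrC1=CC=C[C@H](O)[C@@H]1O | starting material
2 | (1S,2S)-3-bromocyclohex-3-ene-1,2-diol | BrC1=CCC[C@H](O)[C@@H]1O | intermediate
3 | (1S,6S)-2-bromo-6-(triethylsilyloxy)cyclohex-2-en-1-ol (C8–OTES, C9–OH) | BrC1=CCC[C@H](O[Si](CC)(CC)CC)[C@@H]1O | intermediate
4 | (1S,6S)-2-bromo-1-(tert-butyldimethylsilyloxy)-6-(triethylsilyloxy)cyclohex-2-ene | BrC1=CCC[C@H](O[Si](CC)(CC)CC)[C@@H]1O[Si](C)(C)C(C)(C)C | intermediate
5 | methyl (5S,6R)-6-(tert-butyldimethylsilyloxy)-5-(triethylsilyloxy)cyclohex-1-ene-1-carboxylate | COC(=O)C1=CCC[C@H](O[Si](CC)(CC)CC)[C@@H]1O[Si](C)(C)C(C)(C)C | intermediate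
6 | methyl (5S,6R)-6-(tert-butyldimethylsilyloxy)-3-oxo-5-(triethylsilyloxy)cyclohex-1-ene-1-carboxylate | COC(=O)C1=CC(=O)C[C@H](O[Si](CC)(CC)CC)[C@@H]1O[Si](C)(C)C(C)(C)C | intermediate
7 | methyl bromoacetate | COC(=O)CBr | starting material
8 | lithium C6–C7 enolate of 6 | COC(=O)C1=CC(O[Li])=C[C@H](O[Si](CC)(CC)CC)[C@@H]1O[Si](C)(C)C(C)(C)C | intermediate
9 | methyl (4S,5S,6R)-6-(tert-butyldimethylsilyloxy)-4-(2-methoxy-2-oxoethyl)-3-oxo-5-(triethylsilyloxy)cyclohex-1-ene-1-carboxylate (C7 arm α, trans to C8–O) | COC(=O)C1=CC(=O)[C@@H](CC(=O)OC)[C@H](O[Si](CC)(CC)CC)[C@@H]1O[Si](C)(C)C(C)(C)C | intermediate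
10 | lithium C6–C7 enolate of 9 | COC(=O)C1=CC(O[Li])=C(CC(=O)OC)[C@H](O[Si](CC)(CC)CC)[C@@H]1O[Si](C)(C)C(C)(C)C | intermediate
11 | methyl (4R,5S,6R)-6-(tert-butyldimethylsilyloxy)-4-(2-methoxy-2-oxoethyl)-3-oxo-5-(triethylsilyloxy)cyclohex-1-ene-1-carboxylate (C7 arm β, all-cis; key-step precursor) | COC(=O)C1=CC(=O)[C@H](CC(=O)OC)[C@H](O[Si](CC)(CC)CC)[C@@H]1O[Si](C)(C)C(C)(C)C | intermediate
12 | methylenecyclobutane | C=C1CCC1 | starting material
13 | 1-methylcyclobutene | CC1=CCC1 | intermediate
14 | cis-anti-cis photoadduct: six-membered C6 ketone (C10 CO2Me, 7β-CH2CO2Me, 8β-OTES, 9β-OTBS) with cyclobutane C1–C10–C5–C4 cis-fused on its α face and cyclobutane C1–C2–C3–C4 anti to the six-membered ring; H-1 and C15 cis | COC(=O)[C@]12[C@@H]3CC[C@]3(C)[C@H]1C(=O)[C@H](CC(=O)OC)[C@H](O[Si](CC)(CC)CC)[C@@H]2O[Si](C)(C)C(C)(C)C | intermediate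
15 | methyl 9β-(tert-butyldimethylsilyloxy)-7β-(2-methoxy-2-oxoethyl)-4-methyl-6-oxo-8β-(triethylsilyloxy)cyclodeca-1(10),4-diene-10-carboxylate, germacrane numbering (ring-cis C1=C10, ring-trans C4=C5) | COC(=O)/C1=C/CC/C(C)=C/C(=O)[C@H](CC(=O)OC)[C@H](O[Si](CC)(CC)CC)[C@@H]1O[Si](C)(C)C(C)(C)C | intermediate
16 | 6α-hydroxy ester from 15 (6α-OH trans to the 7β arm) | COC(=O)/C1=C/CC/C(C)=C/[C@@H](O)[C@H](CC(=O)OC)[C@H](O[Si](CC)(CC)CC)[C@@H]1O[Si](C)(C)C(C)(C)C | intermediate
17 | trans-fused 12,6α-lactone: methyl 9β-(tert-butyldimethylsilyloxy)-8β-(triethylsilyloxy)germacra-1(10),4-dien-12,6α-olid-14-oate (ring-cis C1=C10, ring-trans C4=C5) | O=C1C[C@@H]2[C@H](O[Si](CC)(CC)CC)[C@H](O[Si](C)(C)C(C)(C)C)/C(C(=O)OC)=C\CC/C(C)=C/[C@H]2O1 | intermediate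
18 | lithium enolate of lactone 17 (C11=C12) | [Li]OC1=C[C@@H]2[C@H](O[Si](CC)(CC)CC)[C@H](O[Si](C)(C)C(C)(C)C)/C(C(=O)OC)=C\CC/C(C)=C/[C@H]2O1 | intermediate
19 | 11-(dimethylaminomethyl) derivative of 17 (C11 configuration not assigned) | O=C1C(CN(C)C)[C@@H]2[C@H](O[Si](CC)(CC)CC)[C@H](O[Si](C)(C)C(C)(C)C)/C(C(=O)OC)=C\CC/C(C)=C/[C@H]2O1 | intermediate
20 | methiodide (trimethylammonium iodide) of 19 | O=C1C(C[N+](C)(C)C)[C@@H]2[C@H](O[Si](CC)(CC)CC)[C@H](O[Si](C)(C)C(C)(C)C)/C(C(=O)OC)=C\CC/C(C)=C/[C@H]2O1.[I-] | intermediate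
21 | methyl 9β-(tert-butyldimethylsilyloxy)-8β-(triethylsilyloxy)germacra-1(10),4,11(13)-trien-12,6α-olid-14-oate | O=C1C(=C)[C@@H]2[C@H](O[Si](CC)(CC)CC)[C@H](O[Si](C)(C)C(C)(C)C)/C(C(=O)OC)=C\CC/C(C)=C/[C@H]2O1 | intermediate
22 | methyl 9β-(tert-butyldimethylsilyloxy)-8β-hydroxygermacra-1(10),4,11(13)-trien-12,6α-olid-14-oate | O=C1C(=C)[C@@H]2[C@H](O)[C@H](O[Si](C)(C)C(C)(C)C)/C(C(=O)OC)=C\CC/C(C)=C/[C@H]2O1 | intermediate
23 | tiglic acid, (E)-2-methylbut-2-enoic acid | C/C=C(\C)C(=O)O | starting material
24 | (E)-2-methylbut-2-en-1-ol | C/C=C(\C)CO | intermediate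
25 | [(2R,3R)-2,3-dimethyloxiran-2-yl]methanol | OC[C@@]1(C)O[C@@H]1C | intermediate
26 | (2S,3R)-2,3-dimethyloxirane-2-carboxylic acid | OC(=O)[C@@]1(C)O[C@@H]1C | intermediate
27 | (2S,3R)-2,3-dimethyloxirane-2-carboxylic 2,4,6-trichlorobenzoic anhydride | O=C(OC(=O)[C@@]1(C)O[C@@H]1C)c1c(Cl)cc(Cl)cc1Cl | intermediate
28 | methyl 9β-(tert-butyldimethylsilyloxy)-8β-[(2S,3R)-2,3-dimethyloxirane-2-carbonyloxy]germacra-1(10),4,11(13)-trien-12,6α-olid-14-oate | O=C1C(=C)[C@@H]2[C@H](OC(=O)[C@@]3(C)O[C@@H]3C)[C@H](O[Si](C)(C)C(C)(C)C)/C(C(=O)OC)=C\CC/C(C)=C/[C@H]2O1 | intermediate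
29 | methyl 8β-[(2S,3R)-2,3-dimethyloxirane-2-carbonyloxy]-9β-hydroxygermacra-1(10),4,11(13)-trien-12,6α-olid-14-oate | O=C1C(=C)[C@@H]2[C@H](OC(=O)[C@@]3(C)O[C@@H]3C)[C@H](O)/C(C(=O)OC)=C\CC/C(C)=C/[C@H]2O1 | intermediate
30 | CNP0262846.1: methyl (4R,5R,6S,7R,8S,9R)-4,5-epoxy-8-[(2S,3R)-2,3-dimethyloxirane-2-carbonyloxy]-9-hydroxygermacra-1(10),11(13)-dien-12,6-olid-14-oate (ring-cis C1=C10) | C=C1C(=O)O[C@H]2[C@H]1[C@H](OC(=O)[C@@]1(C)O[C@@H]1C)[C@H](O)/C(C(=O)OC)=C\CC[C@@]1(C)O[C@H]21 | target

Total step count: 20 steps. Longest linear sequence: 16 steps (1 to 30 through steps 1–7, 9–14 and 18–20); the side branches are step 8 (13) and steps 15–17 (26).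

Steps most likely to fail

Step 9. What may go wrong is loss of ring-fusion control: the biradical may close to trans-fused cyclobutanes, and relaxing them with base would also epimerise the contra-thermodynamic C7 centre. The fallback moves the cycloaddition one stage earlier, to enone 6, which has no C7 stereocentre. Irradiation of 6 with 13 under the same conditions should give the tricyclic ketone lacking the C7 arm F1, which can be equilibrated freely at C5 with catalytic DBU. Enolate alkylation of F1 (LiN(SiMe3)2, THF, −78 °C, then 7) should then give the 7-epi photoadduct F2, the arm entering anti to the C8 silyloxy group. Re-enolisation of F2 and an acetic acid quench at −78 °C set C7 as in step 7. The fallback sets out from 6 and rejoins the route at 14.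

Step 10. What may go wrong is loss of alkene-geometry control in the fragmentation of the 1,4-diyl (boat or alternative chair pathway), which would deliver the enoate with ring-trans geometry. The fallback postpones the correction until the ketone is gone. The ring-trans enoate dienone F3 obtained from 14 is reduced and lactonised as in step 11, through the 6α-hydroxy ester F4 to the ring-trans enoate lactone F5. In F5 the enoate is the only conjugate acceptor left, so catalytic PhSH with DBU in THF (reversible thia-Michael addition and elimination at C1) should equilibrate C1=C10 towards the ring-cis isomer without touching C4=C5. The fallback sets out from 14 and rejoins the route at 17.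

Step 11. What may go wrong is poor or inverted facial selectivity of hydride delivery to C6 in the flexible ten-membered ring, which would give the 6β-alcohol. The fallback closes the lactone with inversion instead. The reduction product of 15 is isolated without acid treatment as the 6β-hydroxy ester F6. LiOH (THF–H2O, 0 °C) hydrolyses its unhindered C12 methyl ester, leaving the conjugated C14 ester, to give the 6β-hydroxy acid F7. Mitsunobu lactonisation of F7 (PPh3, DIAD, THF, 0 °C) then displaces the activated C6 oxygen by the carboxylate with inversion and gives the trans-fused lactone. The fallback sets out from 15 and rejoins the route at 17.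

Further compounds

F1 | step 9 | cis-anti-cis photoadduct of 6 and 13 lacking the C7 arm (8β-OTES, 9β-OTBS) | COC(=O)[C@]12[C@@H]3CC[C@]3(C)[C@H]1C(=O)C[C@H](O[Si](CC)(CC)CC)[C@@H]2O[Si](C)(C)C(C)(C)C
F2 | step 9 | 7-epi photoadduct (C7 arm α) | COC(=O)[C@]12[C@@H]3CC[C@]3(C)[C@H]1C(=O)[C@@H](CC(=O)OC)[C@H](O[Si](CC)(CC)CC)[C@@H]2O[Si](C)(C)C(C)(C)C
F3 | step 10 | isomer of 15 with ring-trans C1=C10 enoate and ring-trans C4=C5 enone | COC(=O)/C1=C\CC/C(C)=C/C(=O)[C@H](CC(=O)OC)[C@H](O[Si](CC)(CC)CC)[C@@H]1O[Si](C)(C)C(C)(C)C
F4 | step 10 | 6α-hydroxy ester from F3 | COC(=O)/C1=C\CC/C(C)=C/[C@@H](O)[C@H](CC(=O)OC)[C@H](O[Si](CC)(CC)CC)[C@@H]1O[Si](C)(C)C(C)(C)C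
F5 | step 10 | isomer of lactone 17 with ring-trans C1=C10 enoate | O=C1C[C@@H]2[C@H](O[Si](CC)(CC)CC)[C@H](O[Si](C)(C)C(C)(C)C)/C(C(=O)OC)=C/CC/C(C)=C/[C@H]2O1
F6 | step 11 | 6β-hydroxy ester (6-epimer of 16) | COC(=O)/C1=C/CC/C(C)=C/[C@H](O)[C@H](CC(=O)OC)[C@H](O[Si](CC)(CC)CC)[C@@H]1O[Si](C)(C)C(C)(C)C
F7 | step 11 | 6β-hydroxy C12 carboxylic acid | COC(=O)/C1=C/CC/C(C)=C/[C@H](O)[C@H](CC(=O)O)[C@H](O[Si](CC)(CC)CC)[C@@H]1O[Si](C)(C)C(C)(C)C
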